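**Strategy.** In labdane numbering, the tetrasubstituted C8=C9 alkene is read as the enol derivative of a C9 ketone whose two α-carbons are C10 and C8. With an enal spanning C5–C6–C7, ring B becomes a [3+3] union, and because the ring-fusion bond C5–C10 also closes ring A, one acyclic silyl enol ether–enal is the whole precursor. An iminium-catalysed intramolecular Mukaiyama–Michael addition (C10 to C5), followed in the same flask by aldol condensation (C8 to C7), should build both rings and both ring stereocentres in one operation. Reductive enol triflation then fixes C8=C9, and a cyclopropanol homoenolate coupling plus methylenation appends the D-glycerate-derived side chain.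

Key step: step 5

Remark: the decalin is C1–C10, C17 is the methyl on C8, C20 the methyl on C10, and the side chain is C11–C16. The target as drawn is the trans-fused (5R,10R,14S) isomer. Compounds 1, 4, 7 and 13 and both antipodes of the imidazolidinone catalyst are taken as purchasable.

Step 1
Reactants: 1 methyl 3,3-dimethylpent-4-enoate
Product: 2 3,3-dimethylpent-4-en-1-ol
Conditions: LiAlH4, Et2O, 0 °C to rt
Reagents that add atoms: none
Why: Hydride reduction of the ester to the primary alcohol should leave the isolated vinyl group untouched.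

Step 2
Reactants: 2 3,3-dimethylpent-4-en-1-ol
Product: 3 5-bromo-3,3-dimethylpent-1-ene
Conditions: CBr4, PPh3, CH2Cl2, 0 °C
Reagents that add atoms: carbon tetrabromide, BrC(Br)(Br)Br
Why: Appel bromination of an unhindered primary alcohol through its alkoxyphosphonium salt should proceed cleanly, and no stereocentre is involved.

Step 3
Reactants: 3 5-bromo-3,3-dimethylpent-1-ene; 4 2-methylpent-1-en-3-one
Product: 6 trimethyl[(4,8,8-trimethyldeca-3,9-dien-3-yl)oxy]silane (E/Z mixture), via Grignard reagent 5 (not isolated)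
Conditions: Mg, THF, rt; then CuBr·SMe2 (5 mol %), Me3SiCl, 4, THF, −78 °C; Et3N, pentane, cold aqueous NaHCO3
Reagents that add atoms: chlorotrimethylsilane, C[Si](C)(C)Cl
Why: Copper-catalysed conjugate addition of the Grignard reagent to the α-methyl vinyl ketone with in situ O-silylation should trap the enolate regiospecifically as the tetrasubstituted C9=C10 silyl enol ether, whose geometry is irrelevant because C10 stays planar until step 5.

Step 4
Reactants: 6 trimethyl[(4,8,8-trimethyldeca-3,9-dien-3-yl)oxy]silane; 7 (E)-but-2-enal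
Product: 8 (2E)-4,4,8-trimethyl-9-[(trimethylsilyl)oxy]undeca-2,8-dienal
Conditions: second-generation Hoveyda–Grubbs catalyst (5 mol %), 7 (5 equiv, freshly distilled), CH2Cl2, 40 °C; chromatography on Et3N-deactivated silica
Reagents that add atoms: none
Why: Olefin cross-metathesis between the hindered terminal vinyl group, which is slow to homodimerise, and the electron-poor enal should give the E-enal under thermodynamic control, while the tetrasubstituted silyl enol ether is too hindered to engage the ruthenium carbene.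

Step 5
Reactants: 8 (2E)-4,4,8-trimethyl-9-[(trimethylsilyl)oxy]undeca-2,8-dienal
Product: 10 (4aR,8aR)-2,5,5,8a-tetramethyl-4a,5,6,7,8,8a-hexahydronaphthalen-1(4H)-one, via keto-aldehyde 9 (not isolated)
Conditions: (2R,5R)-5-benzyl-2-tert-butyl-3-methylimidazolidin-4-one trifluoroacetate (20 mol %), H2O (2 equiv), CH2Cl2/i-PrOH, −20 °C to rt; then p-TsOH·H2O (30 mol %), 40 °C, same flask without work-up
Reagents that add atoms: none
Why: The amine salt condenses with the C7 aldehyde to an E-iminium ion whose β-carbon C5 is attacked by C10 of the tethered silyl enol ether (intramolecular Mukaiyama–Michael addition, forming C5–C10); loss of the silyl group to water and enamine hydrolysis release keto-aldehyde 9, whose C8 then adds to the C7 carbonyl under acid and dehydrates (aldol condensation, forming C7–C8 and the C7=C8–C9=O enone). The closest known reaction types are the iminium-catalysed Mukaiyama–Michael addition of silyl enol ethers to enals and the Michael/aldol-condensation [3+3] annulation to cyclohexenones. Ring A closes in a 6-(enolexo)-exo-trig mode at C5 and ring B in a 6-(enolendo)-exo-trig mode at C7. C5 is set by the catalyst, whose benzyl group shields one face of the iminium ion so that C10 should add to the Re face (5R); C10 is set relative to C5 in a chair transition state with C6 equatorial, where the bulky silyloxyalkylidene arm avoids the syn-axial C4 methyl, so the C10 methyl becomes axial and anti to H5 (trans fusion, 10R). The step needs site selectivity, which the substrate secures: C4 is quaternary so the enal cannot form a dienamine, C10 is the only enol carbon that reaches C5 through a six-membered ring, and in 9 the C10 side of the ketone is quaternary so only C8 can condense with C7.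

Step 6
Reactants: 10 (4aR,8aR)-2,5,5,8a-tetramethyl-4a,5,6,7,8,8a-hexahydronaphthalen-1(4H)-one
Product: 12 (4aR,8aR)-2,5,5,8a-tetramethyl-3,4,4a,5,6,7,8,8a-octahydronaphthalen-1-yl trifluoromethanesulfonate, via lithium enolate 11 (not isolated)
Conditions: LiBH(s-Bu)3, THF, −78 °C; then PhNTf2, −78 °C to rt
Reagents that add atoms: N-phenylbis(trifluoromethanesulfonimide), O=S(=O)(N(c1ccccc1)S(=O)(=O)C(F)(F)F)C(F)(F)F
Why: Conjugate hydride delivery to C7 of the α-methyl enone (the C9 carbonyl is shielded by quaternary C10 against 1,2-attack) should give the C8=C9 enolate regiospecifically, and its O-sulfonylation locks the tetrasubstituted alkene in place.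

Step 7
Reactants: 13 methyl (4R)-2,2-dimethyl-1,3-dioxolane-4-carboxylate
Product: 14 1-[(4R)-2,2-dimethyl-1,3-dioxolan-4-yl]cyclopropan-1-ol
Conditions: EtMgBr (3 equiv), Ti(OiPr)4 (0.5 equiv), THF, 0 °C to rt
Reagents that add atoms: ethylmagnesium bromide, CC[Mg]Br
Why: In the Kulinkovich cyclopropanation the titanacyclopropane formed from EtMgBr and Ti(OiPr)4 adds twice to the ester carbonyl as a 1,2-dicarbanion equivalent, and the C14 stereocentre is not enolised and is carried through unchanged.

Step 8
Reactants: 12 (4aR,8aR)-2,5,5,8a-tetramethyl-3,4,4a,5,6,7,8,8a-octahydronaphthalen-1-yl trifluoromethanesulfonate; 14 1-[(4R)-2,2-dimethyl-1,3-dioxolan-4-yl]cyclopropan-1-ol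
Product: 15 1-[(4R)-2,2-dimethyl-1,3-dioxolan-4-yl]-3-[(4aR,8aR)-2,5,5,8a-tetramethyl-3,4,4a,5,6,7,8,8a-octahydronaphthalen-1-yl]propan-1-one
Conditions: Pd(OAc)2 (5 mol %), XPhos (10 mol %), Cs2CO3, toluene, 60 °C
Reagents that add atoms: none
Why: In this palladium-catalysed ring-opening cross-coupling of a cyclopropanol, zerovalent palladium inserts into the alkenyl triflate, alkoxide exchange and strain-driven β-carbon elimination give a palladium homoenolate, and reductive elimination forms C9–C11 while the triflate position fixes C8=C9.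

Step 9
Reactants: 15 1-[(4R)-2,2-dimethyl-1,3-dioxolan-4-yl]-3-[(4aR,8aR)-2,5,5,8a-tetramethyl-3,4,4a,5,6,7,8,8a-octahydronaphthalen-1-yl]propan-1-one
Product: 16 (4S)-2,2-dimethyl-4-{4-[(4aR,8aR)-2,5,5,8a-tetramethyl-3,4,4a,5,6,7,8,8a-octahydronaphthalen-1-yl]but-1-en-2-yl}-1,3-dioxolane
Conditions: Ph3PCH3Br, KN(SiMe3)2, THF, −78 to 0 °C
Reagents that add atoms: methyltriphenylphosphonium bromide, C[P+](c1ccccc1)(c1ccccc1)c1ccccc1.[Br-]
Why: Wittig methylenation of the C13 ketone with the non-stabilised ylide at low temperature should install C16 without epimerising the α-alkoxy centre C14, whose descriptor changes from R to S only through the priority rules.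

Step 10
Reactants: 16 (4S)-2,2-dimethyl-4-{4-[(4aR,8aR)-2,5,5,8a-tetramethyl-3,4,4a,5,6,7,8,8a-octahydronaphthalen-1-yl]but-1-en-2-yl}-1,3-dioxolane
Product: 17 (2S)-3-methylidene-5-[(4aR,8aR)-2,5,5,8a-tetramethyl-3,4,4a,5,6,7,8,8a-octahydronaphthalen-1-yl]pentane-1,2-diol
Conditions: AcOH/H2O (4:1), 40 °C
Reagents that add atoms: none
Why: Mild acid hydrolysis of the isopropylidene acetal should free the diol without isomerising either alkene or ionising the allylic C14–O bond.

Step 11
Reactants: 17 (2S)-3-methylidene-5-[(4aR,8aR)-2,5,5,8a-tetramethyl-3,4,4a,5,6,7,8,8a-octahydronaphthalen-1-yl]pentane-1,2-diol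
Product: 18 (2S)-3-methylidene-5-[(4aR,8aR)-2,5,5,8a-tetramethyl-3,4,4a,5,6,7,8,8a-octahydronaphthalen-1-yl]pentane-1,2-diyl diacetate (CNP0227767.1)
Conditions: Ac2O, pyridine, DMAP (cat.), CH2Cl2, 0 °C to rt
Reagents that add atoms: acetic anhydride, CC(=O)OC(C)=O
Why: DMAP-catalysed acylation of both hydroxyl groups should give the diacetate without touching any stereocentre.

**Compound list**

1 | methyl 3,3-dimethylpent-4-enoate | COC(=O)CC(C)(C)C=C | starting material
2 | 3,3-dimethylpent-4-en-1-ol | OCCC(C)(C)C=C | intermediate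
3 | 5-bromo-3,3-dimethylpent-1-ene | BrCCC(C)(C)C=C | intermediate
4 | 2-methylpent-1-en-3-one | CCC(=O)C(C)=C | starting material
5 | (3,3-dimethylpent-4-en-1-yl)magnesium bromide | C=CC(C)(C)CC[Mg]Br | intermediate (not isolated)
6 | trimethyl[(4,8,8-trimethyldeca-3,9-dien-3-yl)oxy]silane, E/Z mixture | CCC(O[Si](C)(C)C)=C(C)CCCC(C)(C)C=C | intermediate
7 | (E)-but-2-enal | C/C=C/C=O | starting material
8 | (2E)-4,4,8-trimethyl-9-[(trimethylsilyl)oxy]undeca-2,8-dienal, E/Z mixture at C8=C9 of the chain | CCC(O[Si](C)(C)C)=C(C)CCCC(C)(C)/C=C/C=O | intermediate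
9 | 2-[(1R,2R)-2,6,6-trimethyl-2-propanoylcyclohexyl]acetaldehyde | CCC(=O)[C@]1(C)CCCC(C)(C)[C@H]1CC=O | intermediate (not isolated)
10 | (4aR,8aR)-2,5,5,8a-tetramethyl-4a,5,6,7,8,8a-hexahydronaphthalen-1(4H)-one | O=C1C(C)=CC[C@@H]2C(C)(C)CCC[C@@]12C | intermediate
11 | lithium (4aR,8aR)-2,5,5,8a-tetramethyl-3,4,4a,5,6,7,8,8a-octahydronaphthalen-1-olate | [Li]OC1=C(C)CC[C@@H]2C(C)(C)CCC[C@@]12C | intermediate (not isolated)
12 | (4aR,8aR)-2,5,5,8a-tetramethyl-3,4,4a,5,6,7,8,8a-octahydronaphthalen-1-yl trifluoromethanesulfonate | O=S(=O)(OC1=C(C)CC[C@@H]2C(C)(C)CCC[C@@]12C)C(F)(F)F | intermediate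
13 | methyl (4R)-2,2-dimethyl-1,3-dioxolane-4-carboxylate | COC(=O)[C@H]1COC(C)(C)O1 | starting material
14 | 1-[(4R)-2,2-dimethyl-1,3-dioxolan-4-yl]cyclopropan-1-ol | OC1(CC1)[C@H]1COC(C)(C)O1 | intermediate
15 | 1-[(4R)-2,2-dimethyl-1,3-dioxolan-4-yl]-3-[(4aR,8aR)-2,5,5,8a-tetramethyl-3,4,4a,5,6,7,8,8a-octahydronaphthalen-1-yl]propan-1-one | O=C(CCC1=C(C)CC[C@@H]2C(C)(C)CCC[C@@]12C)[C@H]1COC(C)(C)O1 | intermediate
16 | (4S)-2,2-dimethyl-4-{4-[(4aR,8aR)-2,5,5,8a-tetramethyl-3,4,4a,5,6,7,8,8a-octahydronaphthalen-1-yl]but-1-en-2-yl}-1,3-dioxolane | C=C(CCC1=C(C)CC[C@@H]2C(C)(C)CCC[C@@]12C)[C@H]1COC(C)(C)O1 | intermediate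
17 | (2S)-3-methylidene-5-[(4aR,8aR)-2,5,5,8a-tetramethyl-3,4,4a,5,6,7,8,8a-octahydronaphthalen-1-yl]pentane-1,2-diol | C=C(CCC1=C(C)CC[C@@H]2C(C)(C)CCC[C@@]12C)[C@@H](CO)O | intermediate
18 | (2S)-3-methylidene-5-[(4aR,8aR)-2,5,5,8a-tetramethyl-3,4,4a,5,6,7,8,8a-octahydronaphthalen-1-yl]pentane-1,2-diyl diacetate | C=C(CCC1=C(C)CC[C@@H]2C(C)(C)CCC[C@@]12C)[C@@H](COC(C)=O)OC(C)=O | target

**Total step count:** 11. **Longest linear sequence:** 10 (steps 1–6 and 8–11; step 7 prepares the side-chain partner).

**Steps most likely to fail**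

Step 5. The acid co-catalyst may protodesilylate the enol ether before the hindered iminium β-carbon C5 is attacked, and facial or ring-fusion selectivity may be incomplete. The fallback separates the two bond formations and uses a stoichiometric chiral imine. It sets out from 6: cross-metathesis with methyl acrylate under the step 4 catalyst and acidic work-up would give methyl (2E)-4,4,8-trimethyl-9-oxoundec-2-enoate F1. Condensation with (S)-1-phenylethylamine (or its antipode, whichever the facial model requires for 10R) would give the ketimine methyl (2E)-4,4,8-trimethyl-9-{[(1S)-1-phenylethyl]imino}undec-2-enoate F2. Heating should cyclise F2 through its more substituted secondary enamine in an aza-ene-type Michael addition to methyl 2-[(1R,2R)-2,6,6-trimethyl-2-{N-[(1S)-1-phenylethyl]propanimidoyl}cyclohexyl]acetate F3. Aqueous acetic acid would hydrolyse F3 to methyl 2-[(1R,2R)-2,6,6-trimethyl-2-propanoylcyclohexyl]acetate F4, and LiAlH4 would reduce F4 to 1-[(1R,2R)-2-(2-hydroxyethyl)-1,3,3-trimethylcyclohexyl]propan-1-ol F5. Swern oxidation of F5 comes back to the route at 9, which p-TsOH closes to 10.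

Step 8. Reductive elimination at the doubly flanked alkenylpalladium may be slow, so β-hydride elimination of the homoenolate can compete, and the carbonate may epimerise the centre next to the new ketone. The fallback builds the 1,1-disubstituted alkene directly by sp2–sp3 coupling. It sets out from 12: Stille coupling with Bu3SnCH=CH2 (Pd(PPh3)4, LiCl, THF, reflux) would give (4aR,8aR)-1-ethenyl-2,5,5,8a-tetramethyl-3,4,4a,5,6,7,8,8a-octahydronaphthalene F6. 9-BBN should hydroborate only its terminal vinyl group to 9-{2-[(4aR,8aR)-2,5,5,8a-tetramethyl-3,4,4a,5,6,7,8,8a-octahydronaphthalen-1-yl]ethyl}-9-borabicyclo[3.3.1]nonane F7. In parallel, ester 13 would be converted with MeNHOMe·HCl and i-PrMgCl into (4R)-N-methoxy-N,2,2-trimethyl-1,3-dioxolane-4-carboxamide F8, with MeMgBr into 1-[(4R)-2,2-dimethyl-1,3-dioxolan-4-yl]ethan-1-one F9, and with KN(SiMe3)2 and PhNTf2 at −78 °C (kinetic deprotonation at the methyl group) into 1-[(4R)-2,2-dimethyl-1,3-dioxolan-4-yl]ethenyl trifluoromethanesulfonate F10. B-alkyl Suzuki–Miyaura coupling of F7 with F10 (Pd(dppf)Cl2, Cs2CO3, DMF/THF/H2O) comes back to the route at 16 and by-passes 15 and step 9.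

Step 4. Metathesis at the vinyl group on quaternary C4 may stall, and the trimethylsilyl enol ether may be lost on silica. The fallback replaces metathesis by oxidative cleavage and olefination. It sets out from 6: mild aqueous acid would give 4,8,8-trimethyldec-9-en-3-one F11, ozonolysis (O3, CH2Cl2, −78 °C; Me2S) would give 2,2,6-trimethyl-7-oxononanal F12, and Wittig reaction with Ph3P=CHCHO, selective for the aldehyde, would give (2E)-4,4,8-trimethyl-9-oxoundec-2-enal F13. F13 would then be submitted to the step 5 catalyst system, with the ketone entering through its more substituted enol in place of the silyl enol ether; this is expected to be slower and comes back to the route at 10.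

Further compounds
F1 | step 5 | methyl (2E)-4,4,8-trimethyl-9-oxoundec-2-enoate | CCC(=O)C(C)CCCC(C)(C)/C=C/C(=O)OC
F2 | step 5 | methyl (2E)-4,4,8-trimethyl-9-{[(1S)-1-phenylethyl]imino}undec-2-enoate | CCC(=N[C@@H](C)c1ccccc1)C(C)CCCC(C)(C)/C=C/C(=O)OC
F3 | step 5 | methyl 2-[(1R,2R)-2,6,6-trimethyl-2-{N-[(1S)-1-phenylethyl]propanimidoyl}cyclohexyl]acetate | CCC(=N[C@@H](C)c1ccccc1)[C@]1(C)CCCC(C)(C)[C@H]1CC(=O)OC
F4 | step 5 | methyl 2-[(1R,2R)-2,6,6-trimethyl-2-propanoylcyclohexyl]acetate | CCC(=O)[C@]1(C)CCCC(C)(C)[C@H]1CC(=O)OC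
F5 | step 5 | 1-[(1R,2R)-2-(2-hydroxyethyl)-1,3,3-trimethylcyclohexyl]propan-1-ol | CCC(O)[C@]1(C)CCCC(C)(C)[C@H]1CCO
F6 | step 8 | (4aR,8aR)-1-ethenyl-2,5,5,8a-tetramethyl-3,4,4a,5,6,7,8,8a-octahydronaphthalene | C=CC1=C(C)CC[C@@H]2C(C)(C)CCC[C@@]12C
F7 | step 8 | 9-{2-[(4aR,8aR)-2,5,5,8a-tetramethyl-3,4,4a,5,6,7,8,8a-octahydronaphthalen-1-yl]ethyl}-9-borabicyclo[3.3.1]nonane | C(CC1=C(C)CC[C@@H]2C(C)(C)CCC[C@@]12C)B1C2CCCC1CCC2
F8 | step 8 | (4R)-N-methoxy-N,2,2-trimethyl-1,3-dioxolane-4-carboxamide | CON(C)C(=O)[C@H]1COC(C)(C)O1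
F9 | step 8 | 1-[(4R)-2,2-dimethyl-1,3-dioxolan-4-yl]ethan-1-one | CC(=O)[C@H]1COC(C)(C)O1
F10 | step 8 | 1-[(4R)-2,2-dimethyl-1,3-dioxolan-4-yl]ethenyl trifluoromethanesulfonate | C=C(OS(=O)(=O)C(F)(F)F)[C@H]1COC(C)(C)O1
F11 | step 4 | 4,8,8-trimethyldec-9-en-3-one | CCC(=O)C(C)CCCC(C)(C)C=C
F12 | step 4 | 2,2,6-trimethyl-7-oxononanal | CCC(=O)C(C)CCCC(C)(C)C=O
F13 | step 4 | (2E)-4,4,8-trimethyl-9-oxoundec-2-enal | CCC(=O)C(C)CCCC(C)(C)/C=C/C=O
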